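The 5 questions are one order and 4 yields of X, all from the same charge in different vessels.

all flasks: Z 13 mol%
- midnight: Q 0.50 M; J 1.10 equiv (fed, over 2.40 min); time 3.0 min; a stirred flask in which J is dosed at a steady rate over 2.40 min without added volume, worked up at 3.0 min
- dawn: Q 0.50 M (fed, over 2.40 min); J 1.10 equiv; time 3.0 min; all but Q at the start; Q goes in evenly over 2.40 min, the run ends at 3.0 min
- dusk: Q 0.50 M; J 1.10 equiv; time 3.0 min; everything together in a closed stirred flask, run for 3.0 min
- autumn: Q 0.50 M; J 1.10 equiv; one stirred flow tank at steady state, fed with the mixture as stated, mean residence time 3.0 min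

    J + Z ⇌ J.Z (K1 = 27 M⁻¹, k1 = 69 M⁻¹ s⁻¹)
    Q + J.Z → Q.J.Z (k2 = 0.36 M⁻¹ s⁻¹)
    Q.J.Z → Z + X (k3 = 2.7 s⁻¹)
    Q ⇌ D (K4 = 2.2, k4 = 0.36 s⁻¹)

- the stated concentrations are those of everything mixed, before any reaction; amounts are the same in each set-up
- the feed brings no volume worth counting
- run time (midnight): 3.0 min

- order of the set-ups by the amount of X at the outlet or at the end, in percent of the Q put in, highest first (midnight / dawn / dusk / autumn)
- amount of X at the outlet or at the end, in percent of the Q put in, midnight
- amount of X at the outlet or at the end, in percent of the Q put in, dawn
- amount of X at the outlet or at the end, in percent of the Q put in, dusk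
- amount of X at the outlet or at the end, in percent of the Q put in, autumn

I look for the concentration that sets the order of the rate. Q and D relax with a half-life of 1.32 s, far shorter than the run of 180 s, so I hold Q at the share f = 31.2% of the pool of Q plus D. In dusk free Q takes up J.Z at 0.0562 s⁻¹ at the start, but J.Z falls back to J and Z at 2.56 s⁻¹, faster, and Q.J.Z breaks up at 2.7 s⁻¹, faster too. So over this run I take J.Z as the resting state, its reaction with Q as the rate-limiting step, and the pool as falling pseudo-first-order at a given J.Z concentration.

The catalyst charge is 0.0650 M. When a fraction 0.5 of the Q has reacted, J stands near 0.235 M, which puts a share s = 86.4% of the catalyst in J.Z. The drain constant, the rate constant of Q binding times f times the J.Z concentration, is then 0.00632 s⁻¹.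

For dusk I have two ways. The exponential fall of the pool gives 67.9%. A mean rate, taken with the pool midway between start and end, gives 72.5%. They part by 4.6 percentage points, and the second cheats: its mean pool is 63.7%, above the 59.7% that the exponential curve averages. I keep the exponential.

The same constant gives autumn 53.2%, and dawn, averaged over its even feed, 47.7%. For midnight, with its J fed over 2.40 min, I carry no number.

The forecast gives dusk 68%, midnight 59%, autumn 54% and dawn 50%, in the order dusk > midnight > autumn > dawn, holding that “feeding Q slowly costs the most because the late Q gets little contact time”. Its dawn stands 2.3 points above mine.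

The flasks give dusk > midnight > autumn > dawn: dusk 67.8%, midnight 59.3%, autumn 53.3%, dawn 49.1%. Dusk's yield has moved by 5 points at a Q charge of 0.437 M or 0.574 M, with the equivalents, the loading and the time held.

In dusk the pool left at 3.00 min is 32.1%, which reads as a mean drain constant of 0.00631 s⁻¹. A neighbour of dawn is charged with 0.12 M of Q, at the same equivalents and loading. Its catalyst charge is 0.0156 M, and with J taken as its charge less that of the catalyst, 0.116 M, the share s is 75.9%. The drain constant falls to 0.00133 s⁻¹, less than in the first reckoning, and the dawn reckoning gives 13.2%. That flask ends with 13.5% of X and 73.5% of its catalyst as J.Z.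

The numbers of this flask stand for no real mixture; the run is a simulation.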